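**Strategy.** Ring A is not brought to the depside coupling ready-made; it is grown on the ester. Its contiguous run C2(OH)–C3(Cl)–C4(OMe)–C5(H) is the four-carbon chain of a 2-chloro-1,3-dimethoxy-1-silyloxybutadiene. C1 (acyl) and C6 (propyl) are the alkyne carbons of a hex-2-ynoate, so the disconnection cuts ring A bonds C1–C2 and C5–C6. One thermal [4+2] benzannulation closes ring A and fixes all five substituents, chlorine included, without any arene halogenation, and the hindered depside C–O bond is already made. The precursor is benzyl olivetolate acylated at ring B O4 with hex-2-ynoic acid. Its chelated O2 is capped as a trimethylsilyl ether that leaves in the same acidic work-up.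

Key step: step 7

**Assumptions and design remarks**
- The double-bond geometries of the chloro enol ether, its dienolate and the diene are left undefined, because each of these carbons ends up in aromatic ring A. The chloro keto ester, its ketal and the cycloadduct are racemic. The target has no stereocentre.
- Chelation distinguishes ring B O2 from O4 only while both are free, so O2 has to be masked after the ynoate is on.
- Masking with a benzyl halide and a carbonate base would place a phenoxide next to an activated aryl ynoate. That invites conjugate addition, acyl transfer and ynoate–allenoate isomerisation.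
- A neutral silylation avoids this and needs no deprotection step of its own. It also leaves a single benzyl ester for the last step, which shortens the contact of the C3–Cl bond with Pd and H2.
- Olivetolic acid can also be bought, in which case step 1 is dropped.

**Step 1**
Reactants: 1 olivetol (5-pentylbenzene-1,3-diol)
Product: 3 olivetolic acid (2,4-dihydroxy-6-pentylbenzoic acid), via magnesium 4-hydroxy-2-oxido-6-pentylbenzoate 2 (not isolated)
Conditions: MeOMgOCO2Me (2 M in DMF, excess), 120 °C; then cold 2 M aq HCl
Reagents that add atoms: methoxymagnesium methyl carbonate MeOMgOCO2Me, CO[Mg]OC(=O)OC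
Why: Stiles-type ortho-carboxylation of a phenol (a relative of the Kolbe–Schmitt reaction) should place CO2 on the ring carbon ortho to one hydroxyl and para to the other, and the six-membered magnesium salicylate chelate drives the otherwise reversible reaction, as established for 5-alkylresorcinols.

**Step 2**
Reactants: 3 olivetolic acid
Product: 4 benzyl olivetolate (benzyl 2,4-dihydroxy-6-pentylbenzoate)
Conditions: BnBr, KHCO3, DMF, rt
Reagents that add atoms: benzyl bromide, BrCc1ccccc1
Why: SN2 O-alkylation of the carboxylate, in which KHCO3 ionises only the carboxylic acid, so both phenols should stay free.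

**Step 3**
Reactants: 4 benzyl olivetolate; 5 hex-2-ynoic acid
Product: 6 benzyl 4-(hex-2-ynoyloxy)-2-hydroxy-6-pentylbenzoate
Conditions: DCC, DMAP (cat.), CH2Cl2, 0 °C to rt
Reagents that add atoms: none
Why: Steglich esterification, site-selective because the ring B C2 hydroxyl is hydrogen-bonded to and flanked by the benzyl ester while the C4 hydroxyl is free; the acyl carbon is still a slim ynoyl group, so the depside C–O bond forms without the steric penalty of a 2,6-disubstituted benzoic acid.

**Step 4**
Reactants: 6 benzyl 4-(hex-2-ynoyloxy)-2-hydroxy-6-pentylbenzoate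
Product: 7 benzyl 4-(hex-2-ynoyloxy)-6-pentyl-2-(trimethylsilyloxy)benzoate
Conditions: BSA, toluene, 60 °C; volatiles removed in high vacuum; used crude under Ar
Reagents that add atoms: N,O-bis(trimethylsilyl)acetamide (BSA), CC(=N[Si](C)(C)C)O[Si](C)(C)C
Why: Neutral trans-silylation of a phenol by a silyl imidate brings in no base, halide or nucleophile that could add to or cleave the aryl ynoate, its by-product is volatile, and any trace of hydrolysis is repaired by the surplus diene of the key step.

**Step 5**
Reactants: 8 methyl 2-chloroacetoacetate (racemic)
Product: 10 methyl 2-chloro-3-methoxybut-2-enoate (E/Z mixture), via methyl 2-chloro-3,3-dimethoxybutanoate 9 (not isolated)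
Conditions: HC(OMe)3, H2SO4 (cat.), MeOH, 50 °C; then distillation from TsOH (cat.)
Reagents that add atoms: trimethyl orthoformate, COC(OC)OC
Why: Acid-catalysed ketalisation with an orthoester, followed by E1-type loss of methanol toward the acidic C2–H, should give the conjugated tetrasubstituted enol ether, as in the standard route to β-methoxycrotonates.

**Step 6**
Reactants: 10 methyl 2-chloro-3-methoxybut-2-enoate
Product: 12 2-chloro-1,3-dimethoxy-1-(trimethylsilyloxy)buta-1,3-diene, via lithium 2-chloro-1,3-dimethoxybuta-1,3-dien-1-olate 11 (not isolated)
Conditions: LiN(iPr)2 (commercial solution), THF, −78 °C; then Me3SiCl, −78 °C to rt; pentane, filtration, bulb-to-bulb distillation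
Reagents that add atoms: chlorotrimethylsilane, C[Si](C)(C)Cl
Why: Kinetic γ-deprotonation of a β-alkoxycrotonate gives the extended enolate, which the hard silyl chloride traps on oxygen; this is the standard preparation of vinylketene silyl acetals, and α-chloro ester enolates are stable at −78 °C.

**Step 7**
Reactants: 7 benzyl 4-(hex-2-ynoyloxy)-6-pentyl-2-(trimethylsilyloxy)benzoate; 12 2-chloro-1,3-dimethoxy-1-(trimethylsilyloxy)buta-1,3-diene
Product: 15 benzyl 4-[(3-chloro-2-hydroxy-4-methoxy-6-propylbenzoyl)oxy]-2-hydroxy-6-pentylbenzoate, via cyclohexadiene cycloadduct 13 (not isolated), via bis-trimethylsilyl depside 14 (not isolated)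
Conditions: 12 (3 equiv), toluene (concentrated), sealed tube, 120 °C; then 1 M aq HCl/THF, rt
Reagents that add atoms: none
Why: The partners combine in a normal-electron-demand Diels–Alder reaction whose two bonds form unevenly (in the extreme, a Mukaiyama–Michael-type conjugate addition of the dienyl ketene acetal and then ring closure), the CH2 terminus of 12 bonding to the propyl-bearing β-carbon of the ynoate (ring A C5–C6) and the ketene acetal carbon to the α-carbon (ring A C1–C2). Ring A, the only ring formed, is closed by this intermolecular [4+2] cycloaddition, with four carbons from 12 and two from the alkyne of 7, to give the 1,4-cyclohexadiene 13. Compound 13 then expels methanol across the ring (OMe from C2, H from C5) to become the arene 14, and the dilute-acid work-up hydrolyses both aryl trimethylsilyl ethers to give 15. The closest known reactions are the benzannulations of 1,3-dialkoxy-1-silyloxybutadienes with alkynoates and haloquinones, which deliver 2-hydroxy-4-alkoxy arenes, and the thermal additions of bis-silyloxydienes to β-alkyl ynoate lactones. Only regioselectivity is needed, and the matched polarisation secures it (largest donor coefficient at the diene CH2, largest acceptor coefficient at the ynoate β-carbon); the single stereocentre of 13 (C2) forms racemic and is erased on aromatisation, so no stereocontrol element is required. The phenolic leaving-group character of ring B lowers the alkyne LUMO below that of an alkyl hex-2-ynoate, 7 has no acidic proton that could quench 12, and surplus 12 traps the liberated methanol before it can attack either aryl ester.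

**Step 8**
Reactants: 15 benzyl 4-[(3-chloro-2-hydroxy-4-methoxy-6-propylbenzoyl)oxy]-2-hydroxy-6-pentylbenzoate
Product: 16 4-[(3-chloro-2-hydroxy-4-methoxy-6-propylbenzoyl)oxy]-2-hydroxy-6-pentylbenzoic acid (target)
Conditions: H2 (1 atm), 10% Pd/C, EtOAc, rt, no base, stopped as soon as 15 is consumed; concentrated below 30 °C
Reagents that add atoms: none
Why: Catalytic hydrogenolysis of a single benzyl ester is much faster than hydrodechlorination of an electron-rich aryl chloride on Pd/C in a neutral, base-free, aprotic medium, and the depside ester, the aryl methyl ether and the phenols are inert.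

**Compound list**
1 | olivetol (5-pentylbenzene-1,3-diol) | CCCCCc1cc(O)cc(O)c1 | starting material
2 | magnesium 4-hydroxy-2-oxido-6-pentylbenzoate (chelated salt, not isolated) | CCCCCc1cc(O)cc([O-])c1C(=O)[O-].[Mg+2] | intermediate
3 | olivetolic acid (2,4-dihydroxy-6-pentylbenzoic acid) | CCCCCc1cc(O)cc(O)c1C(=O)O | intermediate
4 | benzyl 2,4-dihydroxy-6-pentylbenzoate | CCCCCc1cc(O)cc(O)c1C(=O)OCc1ccccc1 | intermediate
5 | hex-2-ynoic acid | CCCC#CC(=O)O | starting material
6 | benzyl 4-(hex-2-ynoyloxy)-2-hydroxy-6-pentylbenzoate | CCCCCc1cc(OC(=O)C#CCCC)cc(O)c1C(=O)OCc1ccccc1 | intermediate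
7 | benzyl 4-(hex-2-ynoyloxy)-6-pentyl-2-(trimethylsilyloxy)benzoate | CCCCCc1cc(OC(=O)C#CCCC)cc(O[Si](C)(C)C)c1C(=O)OCc1ccccc1 | intermediate
8 | methyl 2-chloroacetoacetate (racemic) | CC(=O)C(Cl)C(=O)OC | starting material
9 | methyl 2-chloro-3,3-dimethoxybutanoate (racemic, not isolated) | CC(OC)(OC)C(Cl)C(=O)OC | intermediate
10 | methyl 2-chloro-3-methoxybut-2-enoate (E/Z mixture) | CC(OC)=C(Cl)C(=O)OC | intermediate
11 | lithium 2-chloro-1,3-dimethoxybuta-1,3-dien-1-olate (geometry undefined, not isolated) | C=C(OC)C(Cl)=C(OC)[O-].[Li+] | intermediate
12 | 2-chloro-1,3-dimethoxy-1-(trimethylsilyloxy)buta-1,3-diene (ketene acetal geometry undefined) | C=C(OC)C(Cl)=C(OC)O[Si](C)(C)C | intermediate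
13 | benzyl 4-{[5-chloro-4,6-dimethoxy-2-propyl-6-(trimethylsilyloxy)cyclohexa-1,4-diene-1-carbonyl]oxy}-6-pentyl-2-(trimethylsilyloxy)benzoate (racemic, not isolated) | CCCCCc1cc(OC(=O)C2=C(CCC)CC(OC)=C(Cl)C2(OC)O[Si](C)(C)C)cc(O[Si](C)(C)C)c1C(=O)OCc1ccccc1 | intermediate
14 | benzyl 4-{[3-chloro-4-methoxy-6-propyl-2-(trimethylsilyloxy)benzoyl]oxy}-6-pentyl-2-(trimethylsilyloxy)benzoate (not isolated) | CCCCCc1cc(OC(=O)c2c(CCC)cc(OC)c(Cl)c2O[Si](C)(C)C)cc(O[Si](C)(C)C)c1C(=O)OCc1ccccc1 | intermediate
15 | benzyl 4-[(3-chloro-2-hydroxy-4-methoxy-6-propylbenzoyl)oxy]-2-hydroxy-6-pentylbenzoate | CCCCCc1cc(OC(=O)c2c(CCC)cc(OC)c(Cl)c2O)cc(O)c1C(=O)OCc1ccccc1 | intermediate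
16 | 4-[(3-chloro-2-hydroxy-4-methoxy-6-propylbenzoyl)oxy]-2-hydroxy-6-pentylbenzoic acid | CCCCCc1cc(OC(=O)c2c(CCC)cc(OC)c(Cl)c2O)cc(O)c1C(=O)O | target

**Total step count:** 8. **Longest linear sequence:** 6 (steps 1, 2, 3, 4, 7, 8). The diene branch (steps 5, 6) joins at step 7.

**Steps most likely to fail**

1. **Step 7.**
   - *What may go wrong:* the β-propyl ynoate may react too slowly with a diene that the C2 chlorine both deactivates and twists out of its s-cis form. The diene would then be lost to silyl migration, hydrolysis or oligomerisation before it adds. Acyl transfer from the activated aryl ester may also compete at the temperature needed.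
   - *Fallback:* it sets out from 4 and comes back to the route at 15. Ring A is made as a free acid by arene chemistry in which symmetry, not electronic bias, fixes the chlorine. Commercial 1,3-dimethoxy-5-propylbenzene (CCCc1cc(OC)cc(OC)c1) is lithiated with n-BuLi in THF at 0 °C between its two methoxy groups to give 2-lithio-1,3-dimethoxy-5-propylbenzene F1. Quenching with C2Cl6 gives 2-chloro-1,3-dimethoxy-5-propylbenzene F2. Rieche formylation (Cl2CHOMe, TiCl4, CH2Cl2, 0 °C) at either of the two equivalent free positions gives 3-chloro-2,4-dimethoxy-6-propylbenzaldehyde F3. BCl3 in CH2Cl2 cleaves only the methoxy group chelated to the aldehyde and gives 3-chloro-2-hydroxy-4-methoxy-6-propylbenzaldehyde F4. Pinnick oxidation (NaClO2, NaH2PO4, sulfamic acid) gives 3-chloro-2-hydroxy-4-methoxy-6-propylbenzoic acid F5. This acid is condensed with the unchelated C4 hydroxyl of 4 using (CF3CO)2O in toluene, the classical depside esterification, to give 15.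

2. **Step 5.**
   - *What may go wrong:* the hindered, electron-poor α-chloro ketone may ketalise incompletely. Prolonged acid and heat during the cracking may also erode the material through loss of HCl.
   - *Fallback:* the chlorine is put onto a preformed enol ether rather than the enol ether onto a chloro ketone. Purchasable methyl (E)-3-methoxybut-2-enoate (CO/C(C)=C/C(=O)OC) takes the place of starting material 8. NCS in MeCN at rt in the dark (ionic conditions) chlorinates the nucleophilic C2, and loss of the C2 proton restores the conjugated enol ether. The route is rejoined at 10. No compound outside the list is made (entry F0).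

3. **Step 8.**
   - *What may go wrong:* hydrodechlorination at ring A C3 may compete with benzyl cleavage on over-long exposure or with an over-active catalyst batch. The salicylic acid may decarboxylate on warm concentration.
   - *Fallback:* it sets out from 15 and comes back at 16 by a non-reductive Lewis-acid debenzylation with BCl3 and pentamethylbenzene as cation scavenger in CH2Cl2 at −78 °C. Boron chelation between ring B O2 and the ester carbonyl directs cleavage to the O–benzyl bond. The unchelated C4 methoxy group of ring A should not be touched at this temperature. No compound outside the list is made (entry F0).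

**Further compounds**
F1 | step 7 | 2-lithio-1,3-dimethoxy-5-propylbenzene | [Li]c1c(OC)cc(CCC)cc1OC
F2 | step 7 | 2-chloro-1,3-dimethoxy-5-propylbenzene | CCCc1cc(OC)c(Cl)c(OC)c1
F3 | step 7 | 3-chloro-2,4-dimethoxy-6-propylbenzaldehyde | CCCc1cc(OC)c(Cl)c(OC)c1C=O
F4 | step 7 | 3-chloro-2-hydroxy-4-methoxy-6-propylbenzaldehyde | CCCc1cc(OC)c(Cl)c(O)c1C=O
F5 | step 7 | 3-chloro-2-hydroxy-4-methoxy-6-propylbenzoic acid | CCCc1cc(OC)c(Cl)c(O)c1C(=O)O
F0 | step 5 | none | none
F0 | step 8 | none | none
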